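The vessel was closed, stirred and isothermal, and it was to run at three substrate charges with one reagent charge.

| setting | dawn | larch | ash | oak |
|---|---|---|---|---|
| substrate | 0.34 M | 0.30 M | 1.0 M | 3.0 M |
| reagent | 1.5 M | 1.50 M | 1.50 M | 1.50 M |
| remark | run made earlier |  |  |  |
| time |  | 3.0 h | 3.0 h | 3.0 h |

- dawn (time / h: triple product / %, substrate / %): 0.833: 3.9, 53.1; 1.50: 15.8, 34.6; 2.50: 33.4, 20.9; 3.00: 40.4, 16.0

(readings scatter by 0.5 percentage points)

- "hardly changes" means that all values lie within two and a half points (for a concentration: within two and a half percent of the largest)

- [triple product] at the end for larch, ash, oak, in this order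
- the course of these numbers from the first flask to the last (falls, then rises / falls all the way / rises all the way / hardly changes / rises, then falls)

I followed one rate, the log-decay rate of the substrate in dawn. By 3.00 h dawn had reached 1.83 in the logarithm of substrate charged over substrate left, and I called this logarithm the dose θ. I assumed that θ is the clock of the chain, so that equal dose means equal percentage of triple product.

Over the first reading of dawn the mean rate was r = 0.760 h⁻¹, a pseudo-first-order rate. Over the whole run its mean was 0.610 h⁻¹. So the slowing factor f, mean rate of the whole run over that first rate, read 0.804.

I kept r for the new flasks, whose reagent charge matches dawn's. I assumed that the slowing grows with the substrate charge c as f = 1/(1 + gc), and dawn gave g = 0.718 M⁻¹. So f was 0.823 for larch, 0.582 for ash and 0.317 for oak. The dose at 3.0 h is then θ = rft, which gave 1.88, 1.33 and 0.723.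

I read dawn's percentages against θ along straight lines, and this gave 0.125 M, 0.251 M and 0.192 M. These were my own figures for larch, ash and oak, in this order, and in them ash stood higher than larch and oak.

The forecast gave 0.13 M, 0.18 M and 0.05 M, with the course rises, then falls. For oak it said “the reagent is exhausted early”, and its figure stood below mine.

The flasks gave 0.127 M, 0.191 M and 0.118 M, with the course rises, then falls.

    substrate + reagent → single product + by-product (k = 0.00980 M⁻¹ min⁻¹)
    reagent + double product → triple product + by-product (k = 0.0140 M⁻¹ min⁻¹)
    2 substrate → homo dimer (k = 0.00280 M⁻¹ min⁻¹)
    reagent ⇌ dormant form (K = 0.220, k = 0.0560 min⁻¹)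
    substrate + single product → side product (k = 0.00170 M⁻¹ min⁻¹)
    reagent + single product → double product + by-product (k = 0.0230 M⁻¹ min⁻¹)

In larch, the dose from the substrate left came to 1.85, beside my 1.88. In oak it came to 1.74, against my 0.723. At the start of larch, the first step used substrate at 8.8 times the rate of the homo dimer step, and at the start of oak that ratio was 0.875. At 3.00 h the homo dimer in oak held 48.9 % of the substrate charged.

The readings were computed from invented constants; noise was put on by code.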